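(Its constants are invented; no experiment stands behind them.)

I ask what this flask holds at the end of its run: how much starting material has reacted, and how much target and side product stand.

starting material 0.050 M (fed, over 50 s); partner 0.0475 M; transfer agent 0.0150 M; initiator 0.55 mM; time 8.0 h; the fed solution adds 0.50 times the starting volume

    initiator → 2 initiating radical (k1 = 0.088 min⁻¹)
    starting material + initiating radical → capped initiator + first chain carrier (k2 = 9.4 × 10⁵ L mol⁻¹ s⁻¹)
    partner + first chain carrier → target + second chain carrier (k3 = 4.3 × 10⁵ L mol⁻¹ s⁻¹)
    starting material + second chain carrier → released group + first chain carrier (k4 = 3.0 × 10⁵ L mol⁻¹ s⁻¹)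
    transfer agent + first chain carrier → side product + idle radical (k5 = 1.2 × 10⁵ L mol⁻¹ s⁻¹)
    2 idle radical → ended radicals (k6 = 3.8 × 10⁶ L mol⁻¹ s⁻¹)
    2 second chain carrier → ended chains (k7 = 6.8 × 10⁸ L mol⁻¹ s⁻¹)
    partner → decomposed reagent (k8 = 0.098 min⁻¹)
    starting material ⇌ dormant form (K9 = 0.94, k9 = 1.8 min⁻¹)

* how much of the starting material has reacted by 8.0 h
* how much target there is at 8.0 h, in percent of the starting material charged
* how much side product there is at 8.0 h, in percent of the starting material charged

- two of one species on the left: rate k times its square, two consumed each time
- every charge counts on the volume at the start, and the solution that is fed holds the whole dose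
- what has gone from starting material into another species counts as reacted, even if it can come back
- run time (flask): 8.0 h

I reckon down a ladder of times and freeze what stops moving on each rung. The first chain carrier lives about 4.50 × 10⁻⁵ s, shorter than the feed of 50 s, so it sits in a steady state. Starting material and dormant form relax with a half-life of 0.187 min, also shorter than the feed, so I freeze their ratio at 0.94. Partner decays with a half-life of 7.07 min and initiator with 7.88 min. Both are far shorter than the run, so I reckon the chain to its end. Transfer agent stays frozen, because the radicals charged, 1.10 mM, are fewer than its 0.0150 M.

Radicals arrive at first at 1.61 × 10⁻⁶ M s⁻¹. With free starting material at half its charge, the second chain carrier stands near 2.44 × 10⁻⁹ M, and its pairing loses 8.10 × 10⁻⁹ M s⁻¹, which is less. So I let each radical end by transfer, and side product comes to 2.20%.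

At each turn the chain goes on through partner or stops at transfer agent, at odds of 11.3 at the start. The feed dilutes both alike. Partner fades while radicals are being born, so I weight those odds by the two decays. That gives the kinetic chain length, target per side product, 5.37. Target is then 11.8%. Starting material is truly used once per radical and once per target, and the remainder splits by the frozen ratio, so conversion is 55.7%.

The forecast says 55.3% (54% to 57%), 11.2% (9.5% to 13%) and 2.1% (1.8% to 2.3%), on the ground that “Nearly every radical ends by transfer”. My target lies above its figure.

The simulation gives 55.3%, 11.0% and 2.19%, inside the forecast's ranges.

In this flask the half-lives of partner and initiator lie close together, 7.07 min against 7.88 min, and half of the target is made by 3.59 min. The flask then stands still: 0% of partner and 0% of initiator remain, with 45% of starting material free, and target per side product reads 5.02 against my 5.37.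

In the neighbour with 0.037 M of transfer agent, the chain length falls to 2.18, which gives 4.79% of target. The computed flask gives 4.66%.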